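**Retrosynthetic overview**

1. The ten-membered ring is opened at C7–C8: an intramolecular electroreductive allylation of an α-keto aldehyde by an acyloxy-methylene lactone gives the ring, the exo-methylene lactone and the C8-OH/C9=O pair in one step.
2. The keto aldehyde comes from a terminal vinyl group; the lactone comes from a Morita–Baylis–Hillman adduct of methyl acrylate after acetonide release.
3. The C4 carbinol comes from MeMgBr addition to an α-alkoxy ketone; the ketone (C3–C4 bond) comes from the D-tartrate bis-Weinreb amide and a Grignard reagent made from (S)-β-citronellene.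
4. Stereocentres: C5/C6 are bought (D-tartrate), C10 is bought (citronellene), C4 is set from C5, and C7/C8 are set from C6.
5. Ring order: dioxolane (bought, temporary), then γ-lactone (step 8), then the ten-membered carbocycle last (step 12).

**Assumptions**

- CNP0270933.1 is taken to be exactly the given SMILES. Carbon locants are germacrane locants: C1–C3 ring CH2 (C1 next to C10), C4 C(OH)Me, C5 CH–O-isobutyryl, C6 lactone CH–O, C7 ring-fusion CH, C8 CHOH, C9 C=O, C10 CHMe, C11=C13 exo-methylene, C12 lactone C=O.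
- Where one reagent does the same transformation at two sites in one operation (steps 3, 9, 11), the half-converted species are not numbered.
- The carbinol centres made in step 7 (C7) and step 10 (C9) are carried as epimer mixtures and left unspecified in the SMILES: C7 becomes sp2 in step 12 and C9 is oxidised in step 11.

Step 1
Reactants: 1 (S)-β-citronellene
Product: 3 (4S)-4-methylhex-5-en-1-ol, via aldehyde 2 (not isolated)
Conditions: O3 (1.0 equiv, Sudan III end point), CH2Cl2/MeOH, −78 °C; then NaBH4, −78 °C → rt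
Reagents that add atoms: ozone, [O-][O+]=O
Why: Chemoselective ozonolysis with reductive work-up, in which electrophilic ozone cleaves the trisubstituted alkene much faster than the vinyl group and NaBH4 reduces the aldehyde in the same flask, leaving the bought C10 centre untouched.

Step 2
Reactants: 3 (4S)-4-methylhex-5-en-1-ol
Product: 4 (3S)-6-bromo-3-methylhex-1-ene
Conditions: CBr4, PPh3, CH2Cl2, 0 °C
Reagents that add atoms: carbon tetrabromide, BrC(Br)(Br)Br
Why: Appel reaction of a primary alcohol under neutral conditions, which cannot touch the remote stereocentre or the vinyl group.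

Step 3
Reactants: 5 dimethyl (4S,5S)-2,2-dimethyl-1,3-dioxolane-4,5-dicarboxylate
Product: 6 (4S,5S)-N4,N5-dimethoxy-N4,N5,2,2-tetramethyl-1,3-dioxolane-4,5-dicarboxamide
Conditions: MeNH(OMe)·HCl, i-PrMgCl, THF, −20 → 0 °C
Reagents that add atoms: N,O-dimethylhydroxylamine hydrochloride, CNOC.Cl
Why: Weinreb amide synthesis by aminolysis of both esters with the chloromagnesium amide is fast at low temperature, where the trans-dioxolane stereocentres from D-tartrate do not epimerise.

Step 4
Reactants: 4 (3S)-6-bromo-3-methylhex-1-ene; 6 (4S,5S)-N4,N5-dimethoxy-N4,N5,2,2-tetramethyl-1,3-dioxolane-4,5-dicarboxamide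
Product: 8 (4S,5S)-N-methoxy-N,2,2-trimethyl-5-[(5S)-5-methylhept-6-enoyl]-1,3-dioxolane-4-carboxamide, via Grignard reagent 7 (not isolated)
Conditions: Mg, THF, rt; then 6 (slight excess), THF, −78 → 0 °C; aq. NH4Cl
Reagents that add atoms: none
Why: Grignard acylation of a Weinreb amide stops at the chelated tetrahedral intermediate, and because the two amides of C2-symmetric 6 are homotopic one equivalent gives a single mono-ketone that joins C3 to C4 without creating a stereocentre.

Step 5
Reactants: 8 (4S,5S)-N-methoxy-N,2,2-trimethyl-5-[(5S)-5-methylhept-6-enoyl]-1,3-dioxolane-4-carboxamide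
Product: 9 (4S,5S)-5-[(2R,6S)-2-hydroxy-6-methyloct-7-en-2-yl]-N-methoxy-N,2,2-trimethyl-1,3-dioxolane-4-carboxamide
Conditions: MeMgBr (1.3 equiv), CH2Cl2/Et2O, −78 °C
Reagents that add atoms: methylmagnesium bromide, C[Mg]Br
Why: Cram-chelate controlled Grignard addition, in which Mg bridges the ketone oxygen and the adjacent dioxolane oxygen on C5 so that methyl adds to the face away from the ring C6 substituent and sets C4 as R, while the ketone outcompetes the Weinreb amide at −78 °C.

Step 6
Reactants: 9 (4S,5S)-5-[(2R,6S)-2-hydroxy-6-methyloct-7-en-2-yl]-N-methoxy-N,2,2-trimethyl-1,3-dioxolane-4-carboxamide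
Product: 10 (4S,5S)-5-[(2R,6S)-2-hydroxy-6-methyloct-7-en-2-yl]-2,2-dimethyl-1,3-dioxolane-4-carbaldehyde
Conditions: DIBAL-H (2.2 equiv), THF, −78 °C; Rochelle salt
Reagents that add atoms: none
Why: DIBAL-H reduction of a Weinreb amide stops at the aldehyde through the stable five-membered aluminium chelate, and the α-alkoxy centre (C6) held in the trans-dioxolane does not epimerise.

Step 7
Reactants: 10 (4S,5S)-5-[(2R,6S)-2-hydroxy-6-methyloct-7-en-2-yl]-2,2-dimethyl-1,3-dioxolane-4-carbaldehyde; 11 methyl acrylate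
Product: 12 methyl 2-[hydroxy{(4R,5S)-5-[(2R,6S)-2-hydroxy-6-methyloct-7-en-2-yl]-2,2-dimethyl-1,3-dioxolan-4-yl}methyl]prop-2-enoate (both carbinol epimers)
Conditions: DABCO (1 equiv), neat methyl acrylate, rt, 4–7 d
Reagents that add atoms: none
Why: Morita–Baylis–Hillman reaction of an α-alkoxy aldehyde with methyl acrylate installs C11–C13, and the new carbinol centre (C7) is formed unselectively on purpose because it is erased in step 12.

Step 8
Reactants: 12 methyl 2-[hydroxy{(4R,5S)-5-[(2R,6S)-2-hydroxy-6-methyloct-7-en-2-yl]-2,2-dimethyl-1,3-dioxolan-4-yl}methyl]prop-2-enoate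
Product: 14 (5R)-5-[(1S,2R,6S)-1,2-dihydroxy-2,6-dimethyloct-7-en-1-yl]-4-hydroxy-3-methylideneoxolan-2-one (C4 epimers), via tetrol ester 13 (not isolated)
Conditions: 1 M HCl, THF, rt; then PPTS (cat.), PhMe, 40 °C
Reagents that add atoms: none
Why: Acid-catalysed acetonide hydrolysis releases the C5/C6 diol and the γ-hydroxyl (C6–OH) closes the five-membered lactone by transesterification in preference to the six-membered alternative from C5–OH, with no change at any stereocentre.

Step 9
Reactants: 14 (5R)-5-[(1S,2R,6S)-1,2-dihydroxy-2,6-dimethyloct-7-en-1-yl]-4-hydroxy-3-methylideneoxolan-2-one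
Product: 15 (2R)-2-[(1S,2R,6S)-2-hydroxy-2,6-dimethyl-1-(2-methylpropanoyloxy)oct-7-en-1-yl]-4-methylidene-5-oxooxolan-3-yl 2-methylpropanoate (C3 epimers)
Conditions: (i-PrCO)2O, pyridine, DMAP (cat.), CH2Cl2, 0 °C → rt
Reagents that add atoms: isobutyric anhydride, CC(C)C(=O)OC(=O)C(C)C
Why: DMAP-catalysed acylation esterifies the two secondary alcohols (C5–OH gives the ester of the target and C7–OH becomes the allylic leaving group) and leaves the tertiary C4–OH free for steric reasons.

Step 10
Reactants: 15 (2R)-2-[(1S,2R,6S)-2-hydroxy-2,6-dimethyl-1-(2-methylpropanoyloxy)oct-7-en-1-yl]-4-methylidene-5-oxooxolan-3-yl 2-methylpropanoate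
Product: 16 (2R)-2-[(1S,2R,6S)-2,7,8-trihydroxy-2,6-dimethyl-1-(2-methylpropanoyloxy)octyl]-4-methylidene-5-oxooxolan-3-yl 2-methylpropanoate (C7′ and ring C3 epimers)
Conditions: OsO4 (2 mol %), NMO, citric acid, t-BuOH/H2O, rt
Reagents that add atoms: N-methylmorpholine N-oxide, C[N+]1([O-])CCOCC1; water, O
Why: Upjohn dihydroxylation in which electrophilic OsO4 prefers the electron-rich vinyl group over the conjugated electron-poor methylene lactone and citric acid keeps the amine by-product protonated so that the allylic ester is not displaced; the new C9 centre is removed in step 11.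

Step 11
Reactants: 16 (2R)-2-[(1S,2R,6S)-2,7,8-trihydroxy-2,6-dimethyl-1-(2-methylpropanoyloxy)octyl]-4-methylidene-5-oxooxolan-3-yl 2-methylpropanoate
Product: 17 (2R)-2-[(1S,2R,6S)-2-hydroxy-2,6-dimethyl-1-(2-methylpropanoyloxy)-7,8-dioxooctyl]-4-methylidene-5-oxooxolan-3-yl 2-methylpropanoate
Conditions: IBX (4 equiv), DMSO, rt; used crude
Reagents that add atoms: none
Why: IBX oxidation converts a vicinal diol into the 1,2-dicarbonyl compound without glycol cleavage under neutral non-basic conditions, so the C10 centre next to the new ketone is not enolised.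

Step 12
Reactants: 17 (2R)-2-[(1S,2R,6S)-2-hydroxy-2,6-dimethyl-1-(2-methylpropanoyloxy)-7,8-dioxooctyl]-4-methylidene-5-oxooxolan-3-yl 2-methylpropanoate
Product: 19 (3aS,4S,6S,10R,11S,11aR)-4,10-dihydroxy-6,10-dimethyl-3-methylidene-2,5-dioxododecahydrocyclodeca[b]furan-11-yl 2-methylpropanoate, via allylindium 18 (not isolated)
Conditions: Pd(PPh3)4 (5 mol %), InBr3 (20 mol %), n-Bu4NBr, DMF (17 added over 12 h to 2 mM), undivided cell, Zn anode, graphite-felt cathode, 3 mA, rt; aq. NH4Cl
Reagents that add atoms: none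
Why: Proposed new method: Pd(0) ionises the allylic isobutyrate of the Morita–Baylis–Hillman-type lactone (Tsuji–Trost ionisation) and In(I), regenerated at the cathode from InBr3 while the zinc anode dissolves, reductively transmetalates the π-allyl to the σ-allylindium 18, which attacks the more electrophilic aldehyde carbonyl through C7 in a closed six-membered transition state on the lactone face anti to the C6 side chain (6,7-trans lactone, C7 S) with the acyl substituent equatorial (7,8-anti, C8 S), closing the ten-membered ring and unveiling the exo-methylene; the closest known reactions are Pd/In(I) umpolung allylation of aldehydes with allylic esters, electrochemically mediated indium Barbier allylation and Cr(II) Nozaki–Hiyama macrocyclisation of bromomethyl acrylates to germacranolides, none of which has been shown as an electrochemical ten-membered ring closure onto an α-keto aldehyde.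

**Compound list**

1 | (S)-β-citronellene, (3S)-3,7-dimethylocta-1,6-diene | C=C[C@@H](C)CCC=C(C)C | starting material
2 | (4S)-4-methylhex-5-enal | C=C[C@@H](C)CCC=O | intermediate (not isolated)
3 | (4S)-4-methylhex-5-en-1-ol | C=C[C@@H](C)CCCO | intermediate
4 | (3S)-6-bromo-3-methylhex-1-ene | C=C[C@@H](C)CCCBr | intermediate
5 | dimethyl (4S,5S)-2,2-dimethyl-1,3-dioxolane-4,5-dicarboxylate, (+)-dimethyl 2,3-O-isopropylidene-D-tartrate | COC(=O)[C@H]1OC(C)(C)O[C@@H]1C(=O)OC | starting material
6 | (4S,5S)-N4,N5-dimethoxy-N4,N5,2,2-tetramethyl-1,3-dioxolane-4,5-dicarboxamide | CON(C)C(=O)[C@H]1OC(C)(C)O[C@@H]1C(=O)N(C)OC | intermediate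
7 | [(4S)-4-methylhex-5-en-1-yl]magnesium bromide | C=C[C@@H](C)CCC[Mg]Br | intermediate (not isolated)
8 | (4S,5S)-N-methoxy-N,2,2-trimethyl-5-[(5S)-5-methylhept-6-enoyl]-1,3-dioxolane-4-carboxamide | C=C[C@@H](C)CCCC(=O)[C@H]1OC(C)(C)O[C@@H]1C(=O)N(C)OC | intermediate
9 | (4S,5S)-5-[(2R,6S)-2-hydroxy-6-methyloct-7-en-2-yl]-N-methoxy-N,2,2-trimethyl-1,3-dioxolane-4-carboxamide | C=C[C@@H](C)CCC[C@@](C)(O)[C@H]1OC(C)(C)O[C@@H]1C(=O)N(C)OC | intermediate
10 | (4S,5S)-5-[(2R,6S)-2-hydroxy-6-methyloct-7-en-2-yl]-2,2-dimethyl-1,3-dioxolane-4-carbaldehyde | C=C[C@@H](C)CCC[C@@](C)(O)[C@H]1OC(C)(C)O[C@@H]1C=O | intermediate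
11 | methyl acrylate | C=CC(=O)OC | starting material
12 | methyl 2-[hydroxy{(4R,5S)-5-[(2R,6S)-2-hydroxy-6-methyloct-7-en-2-yl]-2,2-dimethyl-1,3-dioxolan-4-yl}methyl]prop-2-enoate (carbinol epimers) | C=C[C@@H](C)CCC[C@@](C)(O)[C@H]1OC(C)(C)O[C@@H]1C(O)C(=C)C(=O)OC | intermediate
13 | methyl (4R,5S,6R,10S)-3,4,5,6-tetrahydroxy-6,10-dimethyl-2-methylidenedodec-11-enoate (C3 epimers) | C=C[C@@H](C)CCC[C@@](C)(O)[C@@H](O)[C@H](O)C(O)C(=C)C(=O)OC | intermediate (not isolated)
14 | (5R)-5-[(1S,2R,6S)-1,2-dihydroxy-2,6-dimethyloct-7-en-1-yl]-4-hydroxy-3-methylideneoxolan-2-one (C4 epimers) | C=C1C(=O)O[C@H](C1O)[C@H](O)[C@](C)(O)CCC[C@H](C)C=C | intermediate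
15 | (2R)-2-[(1S,2R,6S)-2-hydroxy-2,6-dimethyl-1-(2-methylpropanoyloxy)oct-7-en-1-yl]-4-methylidene-5-oxooxolan-3-yl 2-methylpropanoate (C3 epimers) | C=C1C(=O)O[C@H](C1OC(=O)C(C)C)[C@H](OC(=O)C(C)C)[C@](C)(O)CCC[C@H](C)C=C | intermediate
16 | (2R)-2-[(1S,2R,6S)-2,7,8-trihydroxy-2,6-dimethyl-1-(2-methylpropanoyloxy)octyl]-4-methylidene-5-oxooxolan-3-yl 2-methylpropanoate (C7′ and ring C3 epimers) | C=C1C(=O)O[C@H](C1OC(=O)C(C)C)[C@H](OC(=O)C(C)C)[C@](C)(O)CCC[C@H](C)C(O)CO | intermediate
17 | (2R)-2-[(1S,2R,6S)-2-hydroxy-2,6-dimethyl-1-(2-methylpropanoyloxy)-7,8-dioxooctyl]-4-methylidene-5-oxooxolan-3-yl 2-methylpropanoate (ring C3 epimers) | C=C1C(=O)O[C@H](C1OC(=O)C(C)C)[C@H](OC(=O)C(C)C)[C@](C)(O)CCC[C@H](C)C(=O)C=O | intermediate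
18 | {[(5R)-5-[(1S,2R,6S)-2-hydroxy-2,6-dimethyl-1-(2-methylpropanoyloxy)-7,8-dioxooctyl]-2-oxo-2,5-dihydrofuran-3-yl]methyl}indium dibromide | Br[In](Br)CC1=C[C@@H](OC1=O)[C@H](OC(=O)C(C)C)[C@](C)(O)CCC[C@H](C)C(=O)C=O | intermediate (not isolated)
19 | CNP0270933.1, (3aS,4S,6S,10R,11S,11aR)-4,10-dihydroxy-6,10-dimethyl-3-methylidene-2,5-dioxododecahydrocyclodeca[b]furan-11-yl 2-methylpropanoate (germacrane locants: C4 R, C5 S, C6 R, C7 S, C8 S, C10 S) | C=C1C(=O)O[C@@H]2[C@@H]1[C@H](O)C(=O)[C@@H](C)CCC[C@@](C)(O)[C@H]2OC(=O)C(C)C | target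

**Step count**

Total: 12 steps. Longest linear sequence: 11 steps (1 → 19 through steps 1, 2 and 4–12); the branch from 5 is 10 steps.

**Steps most likely to fail, with fallbacks**

Step 12 (the proposed electroreductive macrocyclisation). Possible failures are oligomerisation, capture of the π-allyl by a hydroxyl group, or protonation of the allyl metal. The fallback uses known halide-based Barbier chemistry. It sets out from 17: MgBr2·OEt2 (CH2Cl2, 0 °C) exchanges the allylic isobutyrate for bromide with allylic transposition and gives (1S,2R,6S)-1-[(2R)-4-(bromomethyl)-5-oxo-2,5-dihydrofuran-2-yl]-2-hydroxy-2,6-dimethyl-7,8-dioxooctyl 2-methylpropanoate F1. This is closed with stoichiometric indium powder in THF/aq. NH4Cl at high dilution (Barbier allylation of the keto-aldehyde hydrate, with the same closed transition state) and comes back to the route at 19.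

Step 5 (C4 configuration). If the addition follows the open Felkin–Anh model instead of the chelate model, the C4 epimer dominates. The fallback introduces the two carbon groups in the reverse order. It sets out from 6: MeMgBr (1 equiv, THF, −78 → 0 °C) gives (4S,5S)-5-acetyl-N-methoxy-N,2,2-trimethyl-1,3-dioxolane-4-carboxamide F2. Grignard reagent 7, premixed with CeCl3 (THF, −78 °C, non-chelating), is then added to the methyl ketone. With the substituents interchanged, the open-model facial preference now delivers the required (4R) carbinol, and the sequence comes back to the route at 9.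

Step 11 (keto aldehyde from the diol). Possible failures are glycol cleavage, over-oxidation or loss of the C10 configuration. The fallback reaches the same compound through an α-ketol. It sets out from 15: RuCl3 (cat.), Oxone, NaHCO3 in EtOAc/MeCN/H2O (ketohydroxylation of the terminal alkene) gives (2R)-2-[(1S,2R,6S)-2,8-dihydroxy-2,6-dimethyl-1-(2-methylpropanoyloxy)-7-oxooctyl]-4-methylidene-5-oxooxolan-3-yl 2-methylpropanoate F3. Its primary alcohol is oxidised with Dess–Martin periodinane (NaHCO3, CH2Cl2, 0 °C), and the sequence comes back to the route at 17.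

**Further compounds**

F1 | step 12 | (1S,2R,6S)-1-[(2R)-4-(bromomethyl)-5-oxo-2,5-dihydrofuran-2-yl]-2-hydroxy-2,6-dimethyl-7,8-dioxooctyl 2-methylpropanoate | BrCC1=C[C@@H](OC1=O)[C@H](OC(=O)C(C)C)[C@](C)(O)CCC[C@H](C)C(=O)C=O
F2 | step 5 | (4S,5S)-5-acetyl-N-methoxy-N,2,2-trimethyl-1,3-dioxolane-4-carboxamide | CC(=O)[C@H]1OC(C)(C)O[C@@H]1C(=O)N(C)OC
F3 | step 11 | (2R)-2-[(1S,2R,6S)-2,8-dihydroxy-2,6-dimethyl-1-(2-methylpropanoyloxy)-7-oxooctyl]-4-methylidene-5-oxooxolan-3-yl 2-methylpropanoate | C=C1C(=O)O[C@H](C1OC(=O)C(C)C)[C@H](OC(=O)C(C)C)[C@](C)(O)CCC[C@H](C)C(=O)CO
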